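# Proposed synthesis of ambuic acid (20) by Diels–Alder union of a 1‑silyloxy‑4‑acetoxy diene with a heptenyl ynal

**Compound numbers used throughout.** 1 (E)-oct-2-enal; 2 dibromodiene; 3, 4 lithium intermediates; 5 ynal; 6 but-2-yne-1,4-diol; 7 stannyl diol; 8 mono-silyl stannane; 9 bromo ester; 10 allylic alcohol; 11 enal; 12 diene; 13 cycloadduct; 14 dienol; 15 epoxy aldehyde; 16 epoxy diol; 17 acetonide; 18 hydroxy acid; 19 keto acid acetonide; 20 target.

## Analysis of the target

Target 20 is a cyclohexenone fused to an oxirane (a 7-oxabicyclo[4.1.0]hept-3-en-2-one) in which every ring carbon is substituted; the ring atoms are labelled here C1 ((E)-hept-1-enyl), C2 (CH2OH), C3 (secondary carbinol), C4 (epoxide CH), C5 (quaternary epoxide carbon carrying the CH2–CH=C(CH3)–CO2H arm) and C6 (ketone). There are three contiguous stereocentres, C3, C4 and C5, all R, with the C3 hydroxyl on the same face as the epoxide oxygen; both side-chain alkenes are E. C4 and C5 are tied together by the oxirane, so the real stereochemical tasks are one absolute configuration (C3) and one relative one (epoxide syn to C3–OH). The sensitive functions are the α,β-epoxy ketone and γ-hydroxy enone (base opens the epoxide and leads towards an arene), the skipped enoate whose doubly allylic CH2 can slip into conjugation, the free acid, and the C2 hydroxymethyl group, whose aldehyde oxidation level is a cis-dienal able to close to a 2H-pyran. The difficulty is density: three different carbon arms and four oxygen functions on six carbons, one of them quaternary, on a ring that at several oxidation levels is one elimination away from a benzene. The strategy rests on the para relation of the C3 and C6 oxygens across C4–C5 together with the tetrasubstituted C1=C2 bond bearing the heptenyl group and a one-carbon arm: C3–C4–C5–C6 is a 1,4-dioxygenated 2-alkylbutadiene (12) and C1–C2 is an alkyne with a formyl group on C2 (5). Their cycloaddition gives the non-aromatic ring 13 with all nineteen skeletal carbons and the C3 stereocentre, from which the epoxide is relayed.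

## Retrosynthetic reasoning

**20 ⇐ 19 ⇐ 18 ⇐ 17 (unmasking and C6 oxidation level).** The last bonds cut are the two C–O bonds of the isopropylidene acetal in 19, which has no base-labile group left to remove. The C6 ketone is taken back to the C6 alcohol 18 because the epoxy enone is the base-sensitive part of the molecule. Both ester cleavages (C6 acetate and methyl ester, 17 → 18) are therefore placed before the oxidation. At that stage the C6 alkoxide is cis to the oxirane and cannot undergo epoxide migration, and the (E)-carboxylate cannot reach C5.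

**17 ⇐ 16 ⇐ 15 (C2 arm).** The acetal ties C3–OH to the C2 hydroxymethyl group so that C6 is the only free hydroxyl when it is oxidised. The hydroxymethyl group is traced to the formyl group of 15 by a 1,2-reduction. Keeping C2 at the aldehyde level up to 15 is deliberate: the formyl group deactivates C1=C2 during the epoxidation.

**15 ⇐ 14 ⇐ 13 (epoxide).** The two C–O bonds of the oxirane are cut back to the C4=C5 alkene of 14. Forward, the free C3 hydroxyl delivers oxygen to its own face, so C4 and C5 follow from C3. In 14 the C6 acetate is on the same face, so nothing opposes the delivery. 14 comes from 13 by removing only the silyl group.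

**13 ⇐ 12 + 5 (key disconnection).** The C2–C3 and C1–C6 bonds are cut. This is the only cut that removes the ring, places both carbon substituents of C1=C2 and both para oxygens in one step, and never passes through an arene. Forward, the reaction must join C6 of 12 to the β-carbon of 5 (regiochemistry), add suprafacially to the (1E,3E)-diene (cis C3–O/C6–O) and choose one diene face (C3 absolute configuration).

**12 ⇐ 11 (diene).** The enol acetate C6–O bond is cut, leaving the formyl group of 11 at C6 and the silyl ether already on C3. Placing the aldehyde at C6 and not at C3 matters for two reasons: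
- With the formyl group on C6, only the C3 hydrogens are γ to it. In the reverse arrangement the doubly activated side-chain CH2 would compete.
- The enol acetate geometry derives from the s-trans enal, and the silyl enol ether geometry is enforced by allylic strain against the fully substituted C5.

**11 ⇐ 10 ⇐ 8 + 9; 8 ⇐ 7 ⇐ 6 (C5 arm).** The C5–CH2 bond is cut between an alkenylstannane (8) and the allylic bromide 9, which brings in the complete enoate arm. The stannane comes from syn-hydrostannation of the symmetrical alkyne 6, followed by silylation of the hydroxyl remote from tin (7 → 8). The tin atom thus marks C5 and differentiates C3–O from C6–O.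

**5 ⇐ 2 ⇐ 1 (ynal).** The formyl–alkyne bond and the alkyne itself are traced to the commercial (E)-enal 1 by one-carbon homologation through dibromide 2, which keeps the E alkene of the heptenyl group.

## Alternatives that were turned down

**Alternative 1: cyclopentadiene template on a quinone, then cycloreversion.**
- Disconnection: the ring carbons come from the 2-alkyl-1,4-benzoquinone A1. Its unsubstituted double bond (the future C1=C2) is masked by cyclopentadiene A2.
- Key step: an oxazaborolidinium-catalysed endo Diels–Alder reaction gives the tricyclic enedione A3.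
- For: this reaction class is established for 2-substituted quinones. The folded shape of A3 then directs nucleophilic epoxidation of C4=C5 and hydride reduction at C3 by substrate control. No intermediate is as close to aromatisation as 13.
- Against: both bonds made in the key step are broken again, in a thermal cycloreversion that must be survived by an epoxide and a skipped enoate. C1 and C2 emerge as bare CH=CH, so the heptenyl group and the hydroxymethyl group must be added one at a time. The hydroxymethyl group is the harder one: C2 is β to the C6 carbonyl and α only to a C3 carbonyl that then has to be told apart from C6. About twelve further operations are foreseen after A3.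
- Comparison: Alternative 1 is stronger on precedent and on enantiocontrol. The chosen route offers in exchange a cycloaddition that keeps every bond it makes and delivers C1=C2 with both carbon substituents, finishing seven steps later.

**Alternative 2: intramolecular Darzens closure.**
- Disconnection: C4–C5 and C5–O are cut to the open-chain (Z)-enone chloro keto aldehyde A4, whose C3 centre would come from a chiral-pool butenolide.
- Key step: base-mediated aldol addition and chloride displacement give the protected epoxy enone A5.
- For: carbocycle and oxirane form together with C6 already a ketone, so there is no oxidation-state shuffle at C6. The absolute configuration is secure, and nothing can aromatise.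
- Against: A4 is a tetrasubstituted (Z)-alkene with four different arms, an α-silyloxy aldehyde and an α-chloro ketone. It is long to assemble, and under the base it can epimerise at C3 or isomerise. The key step must select one of four C4/C5 diastereomers, which depends on the aldol face at an α-oxygenated aldehyde and on a chlorohydrin geometry that allows backside closure. The acid arm has to travel as a PMB ether, costing three late steps.
- Comparison: Alternative 2 is stronger in oxidation-state economy. The chosen route reaches its key-step precursor 12 in five steps and relays the stereotriad from one centre by a dependable directed epoxidation, so its risk sits in one step.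

**Alternative 3: ring-closing enyne metathesis.**
- Disconnection: the C1=C2 ring bond is cut to the epoxy enyne A6, whose C3–C5 triad comes from a Sharpless epoxidation.
- Key step: a ruthenium carbene (second-generation Grubbs catalyst, (H2IMes)(PCy3)Cl2Ru=CHPh) closes A6 to the 1-vinylcyclohexene A7.
- For: absolute and relative configuration come from a very reliable asymmetric epoxidation. The metathesis is neutral, and no aromatisation channel exists.
- Against: the closure must join a 1,1-disubstituted alkene to an alkyne next to a quaternary epoxide carbon and form a tetrasubstituted ring alkene, the slowest case of this reaction. A7 carries a vinyl group where heptenyl is needed, which means a site- and E-selective cross-metathesis on a conjugated diene. The acid arm is only a protected hydroxyethyl group, so deprotection, oxidation, olefination and hydrolysis remain, as do C6 desilylation and oxidation. At least ten steps follow A7.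
- Comparison: Alternative 3 is stronger on stereochemical certainty and functional-group safety. The chosen route carries the complete heptenyl and enoate arms into the ring-forming step and is about half as long after it.

Key step: step 8

**Remarks on the chemistry.**
- Ring positions are called C1–C6 as defined in the analysis. In the systematic names of 13 and 14 the ring locants 3 and 6 coincide with C3 and C6. In the 7-oxabicyclo[4.1.0]heptene names, locants 1, 2, 3, 4, 5, 6 correspond to C5, C6, C1, C2, C3, C4.
- The sense of induction of the boron catalyst for this new diene/ynal pair is to be established on the first run.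

## Route

Step 1
Reactants: 1 (E)-oct-2-enal
Product: 2 (3E)-1,1-dibromonona-1,3-diene
Conditions: CBr4, PPh3, CH2Cl2, 0 °C
Reagents that add atoms: carbon tetrabromide, BrC(Br)(Br)Br
Why: Ramirez dibromo-olefination (first stage of the Corey–Fuchs sequence): the ylide Ph3P=CBr2 formed in the flask undergoes a Wittig reaction with the aldehyde and leaves the existing E alkene untouched.

Step 2
Reactants: 2 (3E)-1,1-dibromonona-1,3-diene
Product: 5 (E)-dec-4-en-2-ynal, via lithium (E)-non-3-en-1-ynide 3 (not isolated), via lithium (E)-1-(dimethylamino)dec-4-en-2-yn-1-olate 4 (not isolated)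
Conditions: n-BuLi (2.1 equiv), THF, −78 °C; DMF, −78 to 0 °C; inverse quench into aq. KH2PO4, 0 °C
Reagents that add atoms: N,N-dimethylformamide, CN(C)C=O (n-butyllithium, [Li]CCCC, supplies only the lithium of 3 and 4)
Why: Second stage of the Corey–Fuchs reaction: Br/Li exchange and Fritsch–Buttenberg–Wiechell 1,2-shift give the alkyne, which the second equivalent of base converts into acetylide 3; formylation with DMF stops at the tetrahedral adduct 4, and the buffered inverse quench releases the ynal without letting dimethylamine add to it.

Step 3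
Reactants: 6 but-2-yne-1,4-diol
Product: 7 (E)-2-(tributylstannyl)but-2-ene-1,4-diol
Conditions: Bu3SnH, Pd(PPh3)2Cl2 (1 mol %), THF, 23 °C
Reagents that add atoms: tributyltin hydride, CCCC[SnH](CCCC)CCCC
Why: Palladium-catalysed syn-hydrostannation; the alkyne is symmetrical so there is no regiochemical question, and syn addition places the two CH2OH groups cis (E descriptor because of tin).

Step 4
Reactants: 7 (E)-2-(tributylstannyl)but-2-ene-1,4-diol
Product: 8 (E)-4-[(tert-butyldimethylsilyl)oxy]-2-(tributylstannyl)but-2-en-1-ol
Conditions: TBSCl (1.0 equiv), imidazole, CH2Cl2, −20 °C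
Reagents that add atoms: tert-butyldimethylsilyl chloride, CC(C)(C)[Si](C)(C)Cl
Why: Sterically controlled monosilylation: the hydroxyl next to the tributylstannyl-bearing carbon is shielded, so the bulky silyl chloride should take the remote C4 hydroxyl (the future C3 oxygen).

Step 5
Reactants: 8 (E)-4-[(tert-butyldimethylsilyl)oxy]-2-(tributylstannyl)but-2-en-1-ol; 9 methyl (E)-4-bromo-2-methylbut-2-enoate
Product: 10 methyl (2E,5Z)-7-[(tert-butyldimethylsilyl)oxy]-5-(hydroxymethyl)-2-methylhepta-2,5-dienoate
Conditions: Pd2(dba)3 (2.5 mol %), AsPh3 (10 mol %), NMP, 40 °C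
Reagents that add atoms: none
Why: Stille coupling of an alkenylstannane with an allylic bromide through a π-allylpalladium intermediate; the bond forms at the primary allyl terminus, which keeps the enoate conjugated and E, and the alkenyl geometry is retained.

Step 6
Reactants: 10 methyl (2E,5Z)-7-[(tert-butyldimethylsilyl)oxy]-5-(hydroxymethyl)-2-methylhepta-2,5-dienoate
Product: 11 methyl (2E,5Z)-7-[(tert-butyldimethylsilyl)oxy]-5-formyl-2-methylhepta-2,5-dienoate
Conditions: MnO2 (activated, excess), CH2Cl2, 23 °C
Reagents that add atoms: none
Why: Neutral, chemoselective MnO2 oxidation of a primary allylic alcohol; the silyl ether and the skipped diene are not affected, and the 5Z geometry is of no consequence because this double bond becomes the central single bond of the diene.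

Step 7
Reactants: 11 methyl (2E,5Z)-7-[(tert-butyldimethylsilyl)oxy]-5-formyl-2-methylhepta-2,5-dienoate
Product: 12 methyl (2E)-4-[(1E,3E)-1-(acetyloxy)-4-[(tert-butyldimethylsilyl)oxy]buta-1,3-dien-2-yl]-2-methylbut-2-enoate
Conditions: Ac2O, Et3N, DMAP (cat.), THF, 50 °C
Reagents that add atoms: acetic anhydride, CC(=O)OC(C)=O
Why: Vinylogous enolisation and O-acylation of an enal to a 1-acetoxydiene: only the C3 hydrogens are γ to the formyl group, the s-trans enal gives the E enol acetate, and allylic strain against the fully substituted C5 should enforce the E silyl enol ether.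

Step 8
Reactants: 12 methyl (2E)-4-[(1E,3E)-1-(acetyloxy)-4-[(tert-butyldimethylsilyl)oxy]buta-1,3-dien-2-yl]-2-methylbut-2-enoate; 5 (E)-dec-4-en-2-ynal
Product: 13 methyl (2E)-4-[(3S,6R)-6-(acetyloxy)-3-[(tert-butyldimethylsilyl)oxy]-4-formyl-5-[(1E)-hept-1-en-1-yl]cyclohexa-1,4-dien-1-yl]-2-methylbut-2-enoate
Conditions: 3,3-diphenyl-1-(o-tolyl)tetrahydro-1H,3H-pyrrolo[1,2-c][1,3,2]oxazaborole (20 mol %, the enantiomer that gives the (3S,6R) adduct) + HN(SO2CF3)2 (18 mol %), CH2Cl2, −78 °C; pH 7 phosphate buffer quench at −78 °C; cold filtration through Et3N-deactivated silica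
Reagents that add atoms: none
Why: Proposed new method: the N-protonated oxazaborolidine binds the formyl oxygen of 5 (B–O coordination supported by a formyl C–H···O contact), lowers the LUMO of the conjugated alkyne π-bond and screens one side of it, while the HOMO of 12 has its largest terminal coefficient at C6 (remote from the silyloxy donor and adjacent to the C5 alkyl group), so C6 bonds first to the ynal β-carbon (C1) and C3 then closes onto the formyl-bearing C2 in a concerted, asynchronous [π4s+π2s] cycloaddition. The closest known reactions are chiral-boron-catalysed Diels–Alder additions of ynals to cyclopentadiene and thermal additions of 1-silyloxy- and 1,4-diacyloxybutadienes to acetylenic carbonyl compounds; their combination on an acyclic 1,4-dioxygenated diene is untested. The six-membered carbocycle is closed by two intermolecular σ-bonds (C1–C6 and C2–C3); in the stepwise limit the second bond would form by 6-(enolexo)-exo-trig attack of the allenolate carbon C2 on the silyloxycarbenium carbon C3. The cis relation of C3–O and C6–O follows from suprafacial addition to the (1E,3E)-diene, both oxygen substituents of which point outward. The absolute configuration (3S,6R) is controlled by the catalyst, which must select one diene face through a single orientation of the bound ynal. The step needs regioselectivity, secured by the matched polarisation of the silyloxy donor and the C5 alkyl group against the weaker acetoxy donor. It needs chemoselectivity for C≡C over the activated C=O (hetero-Diels–Alder or Mukaiyama-type addition), which the linear, sterically open ynal β-carbon should favour. It also needs survival of an adduct that can lose acetic acid to an arene, hence the robust TBS ether, −78 °C and a neutral quench.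

Step 9
Reactants: 13 methyl (2E)-4-[(3S,6R)-6-(acetyloxy)-3-[(tert-butyldimethylsilyl)oxy]-4-formyl-5-[(1E)-hept-1-en-1-yl]cyclohexa-1,4-dien-1-yl]-2-methylbut-2-enoate
Product: 14 methyl (2E)-4-[(3S,6R)-6-(acetyloxy)-4-formyl-5-[(1E)-hept-1-en-1-yl]-3-hydroxycyclohexa-1,4-dien-1-yl]-2-methylbut-2-enoate
Conditions: HF·pyridine, excess pyridine, THF, 0 °C; used at once in step 10
Reagents that add atoms: none
Why: Buffered fluoride cleavage of a secondary silyl ether; the acetate is inert to HF·pyridine, and the excess pyridine keeps the medium close to neutral so that neither ionisation of the doubly allylic C–O bonds nor base-induced elimination is promoted.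

Step 10
Reactants: 14 methyl (2E)-4-[(3S,6R)-6-(acetyloxy)-4-formyl-5-[(1E)-hept-1-en-1-yl]-3-hydroxycyclohexa-1,4-dien-1-yl]-2-methylbut-2-enoate
Product: 15 methyl (2E)-4-[(1S,2S,5R,6R)-2-(acetyloxy)-4-formyl-3-[(1E)-hept-1-en-1-yl]-5-hydroxy-7-oxabicyclo[4.1.0]hept-3-en-1-yl]-2-methylbut-2-enoate
Conditions: VO(acac)2 (5 mol %), t-BuOOH (in decane), CH2Cl2, 0 °C
Reagents that add atoms: tert-butyl hydroperoxide, CC(C)(C)OO
Why: Hydroxyl-directed epoxidation: the vanadate ester of the C3 hydroxyl delivers the peroxide oxygen to the adjacent C4=C5 bond on the hydroxyl face, which sets C4 and C5 syn to C3–OH; C1=C2 is deactivated by the formyl group and the side-chain alkenes carry no directing hydroxyl.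

Step 11
Reactants: 15 methyl (2E)-4-[(1S,2S,5R,6R)-2-(acetyloxy)-4-formyl-3-[(1E)-hept-1-en-1-yl]-5-hydroxy-7-oxabicyclo[4.1.0]hept-3-en-1-yl]-2-methylbut-2-enoate
Product: 16 methyl (2E)-4-[(1S,2S,5R,6R)-2-(acetyloxy)-3-[(1E)-hept-1-en-1-yl]-5-hydroxy-4-(hydroxymethyl)-7-oxabicyclo[4.1.0]hept-3-en-1-yl]-2-methylbut-2-enoate
Conditions: NaBH4, CeCl3·7H2O, MeOH, −78 °C
Reagents that add atoms: none
Why: Luche reduction: the cerium salt directs hydride to the carbonyl carbon (1,2-addition) of the dienal, and the low temperature spares the acetate, the epoxide and both esters.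

Step 12
Reactants: 16 methyl (2E)-4-[(1S,2S,5R,6R)-2-(acetyloxy)-3-[(1E)-hept-1-en-1-yl]-5-hydroxy-4-(hydroxymethyl)-7-oxabicyclo[4.1.0]hept-3-en-1-yl]-2-methylbut-2-enoate
Product: 17 acetonide of 16: the C3 oxygen and the oxygen of the C2 hydroxymethyl group joined by C(CH3)2 in a 2,2-dimethyl-1,3-dioxane ring; C6 acetate, epoxide and methyl ester retained (C3 R, C4 R, C5 S, C6 S)
Conditions: Me2C(OMe)2, PPTS (cat.), CH2Cl2, 23 °C
Reagents that add atoms: 2,2-dimethoxypropane, COC(C)(C)OC
Why: Acid-catalysed transacetalisation of a 1,3-diol to a six-membered isopropylidene acetal; the weak acid does not open the trisubstituted epoxide, and the acetal leaves C6 as the only oxygen to be freed next.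

Step 13
Reactants: 17 acetonide of 16 (C6 acetate, methyl ester)
Product: 18 hydroxy acid: the acetonide of (2E)-4-[(1S,2S,5R,6R)-2,5-dihydroxy-3-[(1E)-hept-1-en-1-yl]-4-(hydroxymethyl)-7-oxabicyclo[4.1.0]hept-3-en-1-yl]-2-methylbut-2-enoic acid across O5 and the hydroxymethyl oxygen (free C6–OH, free CO2H)
Conditions: LiOH·H2O, THF/MeOH/H2O, 0 to 23 °C; then 0.5 M HCl to pH 4, 0 °C
Reagents that add atoms: lithium hydroxide, [Li+].[OH-] (its oxygen ends in the carboxyl group)
Why: Saponification of the acetate and the methyl ester in one operation while the ring is still at the alcohol level at C6: the C6 alkoxide is cis to the oxirane and cannot attack C5 from the rear (no epoxide migration), the (E)-carboxylate cannot reach the epoxide, and no base-sensitive epoxy enone is yet present.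

Step 14
Reactants: 18 hydroxy acid acetonide
Product: 19 keto acid: the C3-O/C2-CH2O acetonide of 20 (C3 R, C4 R, C5 R)
Conditions: Dess–Martin periodinane, CH2Cl2, 0 to 23 °C
Reagents that add atoms: none
Why: Dess–Martin oxidation of the secondary allylic C6 alcohol to the enone under near-neutral conditions that tolerate the free acid, the epoxide, the acetal and the diene; the C6 stereocentre, which only served to make the diene addition suprafacial, disappears.

Step 15
Reactants: 19 keto acid acetonide
Product: 20 (2E)-4-[(1R,5R,6R)-3-[(1E)-hept-1-en-1-yl]-5-hydroxy-4-(hydroxymethyl)-2-oxo-7-oxabicyclo[4.1.0]hept-3-en-1-yl]-2-methylbut-2-enoic acid (ambuic acid)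
Conditions: CF3CO2H/H2O, CH2Cl2, 0 °C
Reagents that add atoms: none
Why: Acid hydrolysis of the isopropylidene acetal; the epoxide is flanked by the ketone and the carbinol carbon, both of which disfavour cationic opening, so it should survive the short acid treatment.

## Compound list

1 | (E)-oct-2-enal | CCCCC/C=C/C=O | starting material
2 | (3E)-1,1-dibromonona-1,3-diene | CCCCC/C=C/C=C(Br)Br | intermediate
3 | lithium (E)-non-3-en-1-ynide | CCCCC/C=C/C#C[Li] | intermediate (not isolated)
4 | lithium (E)-1-(dimethylamino)dec-4-en-2-yn-1-olate | CCCCC/C=C/C#CC(O[Li])N(C)C | intermediate (not isolated)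
5 | (E)-dec-4-en-2-ynal | CCCCC/C=C/C#CC=O | intermediate
6 | but-2-yne-1,4-diol | OCC#CCO | starting material
7 | (E)-2-(tributylstannyl)but-2-ene-1,4-diol | OC/C(=C\CO)[Sn](CCCC)(CCCC)CCCC | intermediate
8 | (E)-4-[(tert-butyldimethylsilyl)oxy]-2-(tributylstannyl)but-2-en-1-ol | OC/C(=C\CO[Si](C)(C)C(C)(C)C)[Sn](CCCC)(CCCC)CCCC | intermediate
9 | methyl (E)-4-bromo-2-methylbut-2-enoate | COC(=O)/C(C)=C/CBr | starting material
10 | methyl (2E,5Z)-7-[(tert-butyldimethylsilyl)oxy]-5-(hydroxymethyl)-2-methylhepta-2,5-dienoate | COC(=O)/C(C)=C/C/C(CO)=C/CO[Si](C)(C)C(C)(C)C | intermediate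
11 | methyl (2E,5Z)-7-[(tert-butyldimethylsilyl)oxy]-5-formyl-2-methylhepta-2,5-dienoate | COC(=O)/C(C)=C/C/C(C=O)=C/CO[Si](C)(C)C(C)(C)C | intermediate
12 | methyl (2E)-4-[(1E,3E)-1-(acetyloxy)-4-[(tert-butyldimethylsilyl)oxy]buta-1,3-dien-2-yl]-2-methylbut-2-enoate | CC(=O)O/C=C(C/C=C(\C)C(=O)OC)/C=C/O[Si](C)(C)C(C)(C)C | intermediate
13 | methyl (2E)-4-[(3S,6R)-6-(acetyloxy)-3-[(tert-butyldimethylsilyl)oxy]-4-formyl-5-[(1E)-hept-1-en-1-yl]cyclohexa-1,4-dien-1-yl]-2-methylbut-2-enoate | CCCCC/C=C/C1=C(C=O)[C@@H](O[Si](C)(C)C(C)(C)C)C=C(C/C=C(\C)C(=O)OC)[C@H]1OC(C)=O | intermediate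
14 | methyl (2E)-4-[(3S,6R)-6-(acetyloxy)-4-formyl-5-[(1E)-hept-1-en-1-yl]-3-hydroxycyclohexa-1,4-dien-1-yl]-2-methylbut-2-enoate | CCCCC/C=C/C1=C(C=O)[C@@H](O)C=C(C/C=C(\C)C(=O)OC)[C@H]1OC(C)=O | intermediate
15 | methyl (2E)-4-[(1S,2S,5R,6R)-2-(acetyloxy)-4-formyl-3-[(1E)-hept-1-en-1-yl]-5-hydroxy-7-oxabicyclo[4.1.0]hept-3-en-1-yl]-2-methylbut-2-enoate | CCCCC/C=C/C1=C(C=O)[C@@H](O)[C@H]2O[C@@]2(C/C=C(\C)C(=O)OC)[C@H]1OC(C)=O | intermediate
16 | methyl (2E)-4-[(1S,2S,5R,6R)-2-(acetyloxy)-3-[(1E)-hept-1-en-1-yl]-5-hydroxy-4-(hydroxymethyl)-7-oxabicyclo[4.1.0]hept-3-en-1-yl]-2-methylbut-2-enoate | CCCCC/C=C/C1=C(CO)[C@@H](O)[C@H]2O[C@@]2(C/C=C(\C)C(=O)OC)[C@H]1OC(C)=O | intermediate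
17 | acetonide of 16 (2,2-dimethyl-1,3-dioxane across O–C3 and the C2 CH2O; C6 acetate and methyl ester retained) | CCCCC/C=C/C1=C2COC(C)(C)O[C@H]2[C@H]3O[C@@]3(C/C=C(\C)C(=O)OC)[C@H]1OC(C)=O | intermediate
18 | hydroxy acid: acetonide as in 17 with free C6–OH and free carboxylic acid | CCCCC/C=C/C1=C2COC(C)(C)O[C@H]2[C@H]3O[C@@]3(C/C=C(\C)C(=O)O)[C@H]1O | intermediate
19 | keto acid: C3-O/C2-CH2O acetonide of 20 | CCCCC/C=C/C1=C2COC(C)(C)O[C@H]2[C@H]3O[C@@]3(C/C=C(\C)C(=O)O)C1=O | intermediate
20 | (2E)-4-[(1R,5R,6R)-3-[(1E)-hept-1-en-1-yl]-5-hydroxy-4-(hydroxymethyl)-2-oxo-7-oxabicyclo[4.1.0]hept-3-en-1-yl]-2-methylbut-2-enoic acid | CCCCC/C=C/C1=C(CO)[C@@H](O)[C@H]2O[C@@]2(C/C=C(\C)C(=O)O)C1=O | target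

## Step count and least certain steps

Total: 15 steps. Longest linear sequence: 13 steps (6 → 20, steps 3–15). The ynal branch (steps 1–2) joins at step 8.

**Step 8 (key step, proposed new method).**
- What may go wrong:
  - addition of the diene to the activated formyl group (hetero-Diels–Alder or Mukaiyama-type) in place of the alkyne;
  - silyl transfer from the dienol ether to the triflimide, which would start an achiral silyl-cation-catalysed background reaction and erode the enantiomeric purity;
  - poor facial selectivity, because the catalyst must fix both the shielded side of the alkyne and the orientation of the formyl group;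
  - loss of acetic acid from the adduct with aromatisation under the Lewis acid.
- Fallback (known chemistry), setting out from 12 and 5 and returning at 15. The two are combined without catalyst in toluene at 25–40 °C in the presence of a trace of 2,6-di-tert-butyl-4-methylphenol. This is the established thermal cycloaddition of silyloxy- and acyloxybutadienes with acetylenic carbonyl compounds. Regiochemistry and the cis relation arise as before, but the product is racemic: 13 together with its enantiomer, methyl (2E)-4-[(3R,6S)-6-(acetyloxy)-3-[(tert-butyldimethylsilyl)oxy]-4-formyl-5-[(1E)-hept-1-en-1-yl]cyclohexa-1,4-dien-1-yl]-2-methylbut-2-enoate F1. The mixture is taken through the operations of steps 9 and 10. This gives 14 with its enantiomer, the (3R,6S)-dienol F2, and then 15 with its enantiomer, methyl (2E)-4-[(1R,2R,5S,6S)-2-(acetyloxy)-4-formyl-3-[(1E)-hept-1-en-1-yl]-5-hydroxy-7-oxabicyclo[4.1.0]hept-3-en-1-yl]-2-methylbut-2-enoate F3. Kinetic resolution with Burkholderia cepacia lipase and vinyl acetate in t-BuOMe at 25 °C follows. By the empirical size rule for lipase acylation of secondary alcohols (larger flank C2, smaller flank C4), the enzyme should acylate F3 to its C3 acetate, methyl (2E)-4-[(1R,2R,5S,6S)-2,5-bis(acetyloxy)-4-formyl-3-[(1E)-hept-1-en-1-yl]-7-oxabicyclo[4.1.0]hept-3-en-1-yl]-2-methylbut-2-enoate F4. Unreacted 15 is separated by chromatography and continues with step 11. A lipase of the opposite preference would be screened if the rule fails here.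

**Step 9 (desilylation of the 1,4-diene).**
- What may go wrong: ionisation or elimination at the doubly allylic C3 and C6 positions during the hours that a TBS ether needs, leading to loss of acetic acid or silanol and aromatisation.
- Fallback, setting out from 7 and returning at 14: the C3 oxygen is carried as a triethylsilyl ether, which is cleaved under much gentler conditions. Silylation of 7 with TESCl/imidazole should give (E)-4-[(triethylsilyl)oxy]-2-(tributylstannyl)but-2-en-1-ol F5. Coupling with 9 as in step 5 gives methyl (2E,5Z)-5-(hydroxymethyl)-2-methyl-7-[(triethylsilyl)oxy]hepta-2,5-dienoate F6. MnO2 oxidation gives methyl (2E,5Z)-5-formyl-2-methyl-7-[(triethylsilyl)oxy]hepta-2,5-dienoate F7. Enol acetylation as in step 7 gives methyl (2E)-4-[(1E,3E)-1-(acetyloxy)-4-[(triethylsilyl)oxy]buta-1,3-dien-2-yl]-2-methylbut-2-enoate F8. Cycloaddition with 5 as in step 8 gives methyl (2E)-4-[(3S,6R)-6-(acetyloxy)-4-formyl-5-[(1E)-hept-1-en-1-yl]-3-[(triethylsilyl)oxy]cyclohexa-1,4-dien-1-yl]-2-methylbut-2-enoate F9. F9 is desilylated with AcOH/THF/H2O at 0 °C within minutes to give 14. The price is a less selective monosilylation and a silyl dienol ether that is more easily transferred in the key step.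

**Step 10 (directed epoxidation).**
- What may go wrong: oxidation of the doubly allylic C3 carbinol to a dienone by the vanadium peroxide, or Lewis-acid-induced dehydration, either of which ends in an arene; and reversible closure of the cis-dienal to a 2H-pyran that removes material from the reaction.
- Fallback, setting out from 14 and returning at 15: hydrogen-bond-directed (Henbest) epoxidation with m-chloroperoxybenzoic acid and solid NaHCO3 in CH2Cl2 at 0 °C. The peracid is delivered to the hydroxyl face of the only electron-rich alkene (C4=C5) without a metal, and the formyl-deactivated C1=C2 and the enoate remain inert. No new compound is involved (F0).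

**Step 7 (dienyl acetate).**
- What may go wrong: slow or incomplete vinylogous enolisation, migration of the skipped side-chain alkene into conjugation on prolonged heating with amine, and a mixture of diene geometries, of which only the (1E,3E)-isomer is a competent diene.
- Fallback, setting out from 11 and returning at 12: two-stage enolisation. Soft enolisation with Me3SiOSO2CF3/Et3N in CH2Cl2 at −78 to 0 °C should give methyl (2E)-4-[(1E,3E)-4-[(tert-butyldimethylsilyl)oxy]-1-[(trimethylsilyl)oxy]buta-1,3-dien-2-yl]-2-methylbut-2-enoate F10. Its more labile trimethylsilyl enol ether is then exchanged for acetate with acetyl fluoride and catalytic Bu4N+ Ph3SiF2− in THF at −20 °C (fluoride-catalysed O-acylation of silyl enol ethers). The TBS dienol ether is kept, and the product is 12.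

## Further compounds

F1 | step 8 | methyl (2E)-4-[(3R,6S)-6-(acetyloxy)-3-[(tert-butyldimethylsilyl)oxy]-4-formyl-5-[(1E)-hept-1-en-1-yl]cyclohexa-1,4-dien-1-yl]-2-methylbut-2-enoate (enantiomer of 13) | CCCCC/C=C/C1=C(C=O)[C@H](O[Si](C)(C)C(C)(C)C)C=C(C/C=C(\C)C(=O)OC)[C@@H]1OC(C)=O
F2 | step 8 | methyl (2E)-4-[(3R,6S)-6-(acetyloxy)-4-formyl-5-[(1E)-hept-1-en-1-yl]-3-hydroxycyclohexa-1,4-dien-1-yl]-2-methylbut-2-enoate (enantiomer of 14) | CCCCC/C=C/C1=C(C=O)[C@H](O)C=C(C/C=C(\C)C(=O)OC)[C@@H]1OC(C)=O
F3 | step 8 | methyl (2E)-4-[(1R,2R,5S,6S)-2-(acetyloxy)-4-formyl-3-[(1E)-hept-1-en-1-yl]-5-hydroxy-7-oxabicyclo[4.1.0]hept-3-en-1-yl]-2-methylbut-2-enoate (enantiomer of 15) | CCCCC/C=C/C1=C(C=O)[C@H](O)[C@@H]2O[C@]2(C/C=C(\C)C(=O)OC)[C@@H]1OC(C)=O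
F4 | step 8 | methyl (2E)-4-[(1R,2R,5S,6S)-2,5-bis(acetyloxy)-4-formyl-3-[(1E)-hept-1-en-1-yl]-7-oxabicyclo[4.1.0]hept-3-en-1-yl]-2-methylbut-2-enoate | CCCCC/C=C/C1=C(C=O)[C@H](OC(C)=O)[C@@H]2O[C@]2(C/C=C(\C)C(=O)OC)[C@@H]1OC(C)=O
F5 | step 9 | (E)-4-[(triethylsilyl)oxy]-2-(tributylstannyl)but-2-en-1-ol | OC/C(=C\CO[Si](CC)(CC)CC)[Sn](CCCC)(CCCC)CCCC
F6 | step 9 | methyl (2E,5Z)-5-(hydroxymethyl)-2-methyl-7-[(triethylsilyl)oxy]hepta-2,5-dienoate | COC(=O)/C(C)=C/C/C(CO)=C/CO[Si](CC)(CC)CC
F7 | step 9 | methyl (2E,5Z)-5-formyl-2-methyl-7-[(triethylsilyl)oxy]hepta-2,5-dienoate | COC(=O)/C(C)=C/C/C(C=O)=C/CO[Si](CC)(CC)CC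
F8 | step 9 | methyl (2E)-4-[(1E,3E)-1-(acetyloxy)-4-[(triethylsilyl)oxy]buta-1,3-dien-2-yl]-2-methylbut-2-enoate | CC(=O)O/C=C(C/C=C(\C)C(=O)OC)/C=C/O[Si](CC)(CC)CC
F9 | step 9 | methyl (2E)-4-[(3S,6R)-6-(acetyloxy)-4-formyl-5-[(1E)-hept-1-en-1-yl]-3-[(triethylsilyl)oxy]cyclohexa-1,4-dien-1-yl]-2-methylbut-2-enoate | CCCCC/C=C/C1=C(C=O)[C@@H](O[Si](CC)(CC)CC)C=C(C/C=C(\C)C(=O)OC)[C@H]1OC(C)=O
F0 | step 10 | none | none
F10 | step 7 | methyl (2E)-4-[(1E,3E)-4-[(tert-butyldimethylsilyl)oxy]-1-[(trimethylsilyl)oxy]buta-1,3-dien-2-yl]-2-methylbut-2-enoate | C[Si](C)(C)O/C=C(C/C=C(\C)C(=O)OC)/C=C/O[Si](C)(C)C(C)(C)C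
A1 | alternative 1 | methyl (2E)-4-(3,6-dioxocyclohexa-1,4-dien-1-yl)-2-methylbut-2-enoate | COC(=O)/C(C)=C/CC1=CC(=O)C=CC1=O
A2 | alternative 1 | cyclopenta-1,3-diene | C1C=CC=C1
A3 | alternative 1 | endo cyclopentadiene–quinone adduct (tricyclic enedione) | O=C1C=C(C/C=C(\C)C(=O)OC)C(=O)[C@H]2[C@@H]1[C@H]1C=C[C@@H]2C1
A4 | alternative 2 | open-chain (Z)-enone aldehyde with the C5 chloro ketone (C5 configuration undefined) | CCCCC/C=C/C(C(=O)C(Cl)C/C=C(\C)COCc1ccc(OC)cc1)=C(\CO[Si](C)(C)C(C)(C)C)[C@@H](O[Si](C)(C)C(C)(C)C)C=O
A5 | alternative 2 | protected epoxycyclohexenone with the C3, C4, C5 triad | CCCCC/C=C/C1=C(CO[Si](C)(C)C(C)(C)C)[C@@H](O[Si](C)(C)C(C)(C)C)[C@H]2O[C@@]2(C/C=C(\C)COCc3ccc(OC)cc3)C1=O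
A6 | alternative 3 | open-chain epoxy enyne (5-methylene-1,3-dioxane, C6 propargylic silyl ether, C6 epimers) | C#CC(O[Si](C)(C)C(C)(C)C)[C@]1(CCOCc2ccc(OC)cc2)O[C@@H]1[C@@H]3OC(C)(C)OCC3=C
A7 | alternative 3 | 1-vinylcyclohexene epoxide with the C3, C4, C5 triad (C6 epimers) | C=CC1=C2COC(C)(C)O[C@H]2[C@H]3O[C@@]3(CCOCc4ccc(OC)cc4)C1O[Si](C)(C)C(C)(C)C
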